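Plan: the silyl group on O7 comes off last. Before that, ring A is cut at C4a–C5 and C8–C8a, and ring C at O1–C8a, C2–C3 and C4a=C8a (flavone numbering).
Feature used: ring A has hydrogen only at C5 and C8 and two neighbouring oxygens at C6 (OMe) and C7 (OH). C5–C6–C7–C8 is therefore a 2,3-dioxygenated butadiene, and C4a=C8a is one double bond of the 2-aryl-4-pyranone that is ring C.
Forward order: ring B is bought as the aroyl chloride. Ring C is built from (phenylthio)acetone, one amide-acetal carbon and the aroyl carbon. Ring A is closed last by cycloaddition and aromatised in the same flask by loss of PhSOH and Me2NH.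
O6 enters as a methyl ether and O7 as a silyl ether on the diene, so no selective protection of a catechol is needed later.
Stereochemistry: the target has no stereocentre. Only the diene geometry (amino group trans to C3) and the suprafacial addition (sulfur on C4a syn to hydrogen on C8a) matter, and every transient centre disappears on aromatisation.
Key step: step 6

Remark: flavone numbering is also applied to the atoms of the diene and the dienophile that become rings A and C, and each enaminone is drawn as the isomer with nitrogen trans to the carbonyl carbon, which such push-pull alkenes reach by easy rotation.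

Step 1
Reactants: 1 methoxyacetone (1-methoxypropan-2-one); 2 N,N-dimethylformamide dimethyl acetal
Product: 3 (3Z)-4-(dimethylamino)-3-methoxybut-3-en-2-one
Conditions: 2 (1.5 equiv), neat, 100 °C, MeOH distilled off
Reagents that add atoms: none
Why: Aminomethylenation of an active methylene with an amide acetal: the methoxy-bearing CH2 is the more acidic α-position and leads to the more substituted push-pull alkene, as alkoxyacetones are known to react, and easy rotation about the polarised C=C lets the amino group settle trans to the acetyl carbon.

Step 2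
Reactants: 3 (3Z)-4-(dimethylamino)-3-methoxybut-3-en-2-one
Product: 4 (1Z)-3-(tert-butyldimethylsilyloxy)-1-(dimethylamino)-2-methoxybuta-1,3-diene
Conditions: NaN(SiMe3)2 (1.05 equiv), THF, −78 °C; TBSCl, −78 °C to rt; filtered under argon, distilled under vacuum
Reagents that add atoms: tert-butyldimethylsilyl chloride (TBSCl), CC(C)(C)[Si](C)(C)Cl
Why: Silyl enol ether formation by kinetic deprotonation of the vinylogous amide at its only acidic site (the acetyl CH3) and O-silylation of the cross-conjugated enolate, the standard way to 1-amino-3-siloxybutadienes, with the C1=C2 geometry carried over from 3.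

Step 3
Reactants: 5 (phenylthio)acetone (1-(phenylthio)propan-2-one); 2 N,N-dimethylformamide dimethyl acetal
Product: 6 (3Z)-4-(dimethylamino)-3-(phenylthio)but-3-en-2-one
Conditions: 2 (1.5 equiv), toluene, 100 °C
Reagents that add atoms: none
Why: The same amide-acetal aminomethylenation, here directed without ambiguity to the CH2 that is acidified by both sulfur and the carbonyl group.

Step 4
Reactants: 6 (3Z)-4-(dimethylamino)-3-(phenylthio)but-3-en-2-one; 7 3,4,5-trimethoxybenzoyl chloride
Product: 9 5-(phenylthio)-2-(3,4,5-trimethoxyphenyl)-4H-pyran-4-one, via enaminodiketone 8 (not isolated)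
Conditions: LiN(SiMe3)2 (2.5 equiv) added to 6 + 7, THF, −78 °C; then 2 M aq HCl, rt
Reagents that add atoms: none
Why: Claisen-type C-acylation of the α'-enolate of the enaminone, generated in the presence of the acid chloride so that it cannot self-condense (the second equivalent of base deprotonates the acidic diketone 8), followed by acid-induced 6-endo-trig addition of the aroyl enol oxygen to the aminomethylene carbon and loss of Me2NH, an established 4-pyranone synthesis.

Step 5
Reactants: 9 5-(phenylthio)-2-(3,4,5-trimethoxyphenyl)-4H-pyran-4-one
Product: 10 5-(phenylsulfinyl)-2-(3,4,5-trimethoxyphenyl)-4H-pyran-4-one (racemic at sulfur)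
Conditions: mCPBA (1.0 equiv), CH2Cl2, −20 to 0 °C
Reagents that add atoms: 3-chloroperoxybenzoic acid (mCPBA), O=C(OO)c1cccc(Cl)c1
Why: Chemoselective sulfide-to-sulfoxide oxidation with one equivalent of peracid in the cold, where the second oxidation is slower and the electron-poor pyranone double bonds and the aryl methyl ethers do not react; the new sulfur stereocentre is formed racemic and is discarded in step 6.

Step 6
Reactants: 10 5-(phenylsulfinyl)-2-(3,4,5-trimethoxyphenyl)-4H-pyran-4-one; 4 (1Z)-3-(tert-butyldimethylsilyloxy)-1-(dimethylamino)-2-methoxybuta-1,3-diene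
Product: 13 7-O-(tert-butyldimethylsilyl)prosogerin D [7-(tert-butyldimethylsilyloxy)-6-methoxy-2-(3,4,5-trimethoxyphenyl)-4H-chromen-4-one], via sulfinyl cycloadduct 11 (not isolated), via aminodihydroflavone 12 (not isolated)
Conditions: 4 (1.5 equiv), toluene, 0 °C to rt until 10 is consumed; then 80 °C, argon sweep
Reagents that add atoms: none
Why: This is a normal-electron-demand Diels–Alder reaction, concerted but very asynchronous: the diene CH2 (future C8), on which the 1-amino and 3-silyloxy donors both concentrate the HOMO, bonds ahead to C8a, the carbon β to both the C4 carbonyl and the sulfinyl group, and the aminated terminus (future C5) then closes onto C4a, so that ring A arises as a six-membered carbocycle by intermolecular (4+2) closure, suprafacial on both partners. The closest known reactions are the cycloadditions of 3-sulfinyl-, 3-formyl-, 3-cyano- and 3-nitrochromones with siloxydienes, which aromatise to xanthones after elimination, and 10 holds the same acceptor-substituted 4-pyranone ring without the fused benzene. Suprafacial addition to the ring double bond fixes the only relationship that matters in 11, sulfur on C4a and hydrogen on C8a on one face, whereas C5 (endo or exo approach) and sulfur may be mixtures because 13 keeps no stereocentre. That syn relationship allows the thermal five-centre syn elimination of PhSOH to 12, and ionisation of the doubly allylic C5–N bond, assisted by the C7 silyloxy group and by O1, followed by loss of a C8 proton, releases Me2NH and gives the arene. Three selectivities are needed: orientation, secured by the matched polarisation just described (the 2-methoxy group opposes it only weakly); site, secured because only C4a=C8a carries the sulfinyl acceptor while C2=C3 is a plain, aryl-blocked vinylogous ester bond; and direction of the sulfoxide elimination, expected toward C8a–H because this restores the pyranone, whereas a C4a=C5 bond would wedge the NMe2 group between the C4 carbonyl and the C6 methoxy group. Holding the mixture at or below room temperature until 10 is used up keeps liberated Me2NH away from the electrophilic C8a of the dienophile.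

Step 7
Reactants: 13 7-O-(tert-butyldimethylsilyl)prosogerin D
Product: 14 prosogerin D [7-hydroxy-6-methoxy-2-(3,4,5-trimethoxyphenyl)-4H-chromen-4-one]
Conditions: Bu4NF (1.1 equiv), AcOH (1.1 equiv), THF, 0 °C
Reagents that add atoms: none
Why: Fluoride-induced cleavage of an aryl silyl ether, driven by the Si–F bond and especially easy for the acidic C7 phenol of a flavone, buffered with AcOH so that the four methyl ethers and ring C stay untouched.

Compound list
1 | methoxyacetone (1-methoxypropan-2-one) | COCC(C)=O | starting material
2 | N,N-dimethylformamide dimethyl acetal | COC(OC)N(C)C | starting material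
3 | (3Z)-4-(dimethylamino)-3-methoxybut-3-en-2-one (nitrogen trans to the acetyl carbon) | CC(=O)/C(OC)=C/N(C)C | intermediate
4 | (1Z)-3-(tert-butyldimethylsilyloxy)-1-(dimethylamino)-2-methoxybuta-1,3-diene (nitrogen trans to C3) | C=C(O[Si](C)(C)C(C)(C)C)/C(OC)=C/N(C)C | intermediate
5 | (phenylthio)acetone (1-(phenylthio)propan-2-one) | CC(=O)CSc1ccccc1 | starting material
6 | (3Z)-4-(dimethylamino)-3-(phenylthio)but-3-en-2-one | CC(=O)/C(Sc1ccccc1)=C/N(C)C | intermediate
7 | 3,4,5-trimethoxybenzoyl chloride | COc1cc(C(=O)Cl)cc(OC)c1OC | starting material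
8 | (4Z)-5-(dimethylamino)-4-(phenylthio)-1-(3,4,5-trimethoxyphenyl)pent-4-ene-1,3-dione (forms in the flask of step 4) | COc1cc(C(=O)CC(=O)/C(Sc2ccccc2)=C/N(C)C)cc(OC)c1OC | intermediate
9 | 5-(phenylthio)-2-(3,4,5-trimethoxyphenyl)-4H-pyran-4-one | O=c1cc(-c2cc(OC)c(OC)c(OC)c2)occ1Sc1ccccc1 | intermediate
10 | 5-(phenylsulfinyl)-2-(3,4,5-trimethoxyphenyl)-4H-pyran-4-one (racemic at sulfur) | O=c1cc(-c2cc(OC)c(OC)c(OC)c2)occ1S(=O)c1ccccc1 | intermediate
11 | cis-fused 7-(tert-butyldimethylsilyloxy)-5-(dimethylamino)-6-methoxy-4a-(phenylsulfinyl)-2-(3,4,5-trimethoxyphenyl)-4a,5,8,8a-tetrahydro-4H-chromen-4-one (racemic; S on C4a and H on C8a on one face; epimers at C5 and at sulfur; forms in the flask of step 6) | O=C1C=C(c3cc(OC)c(OC)c(OC)c3)O[C@@H]2CC(O[Si](C)(C)C(C)(C)C)=C(OC)C(N(C)C)[C@]12S(=O)c1ccccc1 | intermediate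
12 | 7-(tert-butyldimethylsilyloxy)-5-(dimethylamino)-6-methoxy-2-(3,4,5-trimethoxyphenyl)-5,8-dihydro-4H-chromen-4-one (racemic; forms in the flask of step 6) | COC1=C(O[Si](C)(C)C(C)(C)C)Cc2oc(-c3cc(OC)c(OC)c(OC)c3)cc(=O)c2C1N(C)C | intermediate
13 | 7-O-(tert-butyldimethylsilyl)prosogerin D | COc1cc2c(=O)cc(-c3cc(OC)c(OC)c(OC)c3)oc2cc1O[Si](C)(C)C(C)(C)C | intermediate
14 | prosogerin D | COc1cc2c(=O)cc(-c3cc(OC)c(OC)c(OC)c3)oc2cc1O | target

Total step count: 7.
Longest linear sequence: 5 steps (steps 3, 4, 5, 6, 7, from 5 to 14). The diene arm adds steps 1 and 2.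

Steps most likely to fail

Step 6. The diene may add in conjugate fashion to C8a without closing the second bond, after which the pyranone opens at O1–C8a. Liberated dimethylamine may attack dienophile that has not yet reacted. In an endo adduct the sulfoxide may eliminate toward C5–H, which would later cost O1 instead of nitrogen. The fallback changes the activating group and separates cycloaddition from aromatisation. It sets out from 9. Excess mCPBA (CH2Cl2, rt) gives the sulfone 5-(phenylsulfonyl)-2-(3,4,5-trimethoxyphenyl)-4H-pyran-4-one F1, a stronger acceptor with no thermal syn-elimination channel. Cycloaddition with 4 at or below room temperature should stop at the cis-fused sulfonyl cycloadduct F2, so no amine is released while dienophile is present. Dilute HCl in THF, the usual treatment of aminosiloxy cycloadducts, hydrolyses the silyl enol ether and removes Me2NH by β-elimination. This gives the enone cis-6-methoxy-4a-(phenylsulfonyl)-2-(3,4,5-trimethoxyphenyl)-8,8a-dihydro-4aH-chromene-4,7-dione F3. Enolisation of its C7 ketone and loss of benzenesulfinic acid across C4a–C8a (helped by Et3N if needed) aromatises ring A. The route is rejoined at 14.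

Step 4. The enolate may be acylated on oxygen, the acidic diketone may quench unreacted enolate by proton transfer, and the amide base may be consumed by the acid chloride. The fallback forms the C2–C3 bond at the alcohol oxidation level. It sets out from 6. The lithium enolate (LiN(SiMe3)2, THF, −78 °C) is added to commercial 3,4,5-trimethoxybenzaldehyde. This aldol addition needs one equivalent of base and has no oxygen-versus-carbon ambiguity. It gives the racemic aldol (1Z)-1-(dimethylamino)-5-hydroxy-2-(phenylthio)-5-(3,4,5-trimethoxyphenyl)pent-1-en-3-one F4. IBX in EtOAc, a known oxidant for turning β-hydroxy ketones into 1,3-diketones, converts it into 8, where the route is rejoined, and acid closes 9 as in step 4.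

Step 2. The very electron-rich diene may be protonated or hydrolysed on isolation, and the enolate may self-condense. The C1=C2 geometry may also drift to the isomer with nitrogen inside, which cannot reach the cycloaddition geometry. The fallback replaces the nitrogen donor by oxygen, which gives a sturdier and less basic diene. It sets out from 3. HCl in MeOH exchanges the amino group and gives the racemic keto acetal 3,4,4-trimethoxybutan-2-one F5. TBSOTf (2.2 equiv) and Et3N in Et2O turn the acetal into the enol ether and the ketone into the silyl enol ether in one operation. The product is (1Z)-3-(tert-butyldimethylsilyloxy)-1,2-dimethoxybuta-1,3-diene F6, a distillable 1-alkoxy-3-siloxydiene. With 10 in toluene at 80–110 °C it should pass through the cis-fused 5-methoxy sulfinyl cycloadduct F7 and the 5-methoxy-5,8-dihydroflavone F8, which lose PhSOH and MeOH. The route is rejoined at 13.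

Further compounds
F1 | step 6 | 5-(phenylsulfonyl)-2-(3,4,5-trimethoxyphenyl)-4H-pyran-4-one | O=c1cc(-c2cc(OC)c(OC)c(OC)c2)occ1S(=O)(=O)c1ccccc1
F2 | step 6 | cis-fused 7-(tert-butyldimethylsilyloxy)-5-(dimethylamino)-6-methoxy-4a-(phenylsulfonyl)-2-(3,4,5-trimethoxyphenyl)-4a,5,8,8a-tetrahydro-4H-chromen-4-one (racemic, epimers at C5) | O=C1C=C(c3cc(OC)c(OC)c(OC)c3)O[C@@H]2CC(O[Si](C)(C)C(C)(C)C)=C(OC)C(N(C)C)[C@]12S(=O)(=O)c1ccccc1
F3 | step 6 | cis-6-methoxy-4a-(phenylsulfonyl)-2-(3,4,5-trimethoxyphenyl)-8,8a-dihydro-4aH-chromene-4,7-dione (racemic) | O=C1C=C(c3cc(OC)c(OC)c(OC)c3)O[C@@H]2CC(=O)C(OC)=C[C@]12S(=O)(=O)c1ccccc1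
F4 | step 4 | (1Z)-1-(dimethylamino)-5-hydroxy-2-(phenylthio)-5-(3,4,5-trimethoxyphenyl)pent-1-en-3-one (racemic) | COc1cc(C(O)CC(=O)/C(Sc2ccccc2)=C/N(C)C)cc(OC)c1OC
F5 | step 2 | 3,4,4-trimethoxybutan-2-one (racemic) | CC(=O)C(OC)C(OC)OC
F6 | step 2 | (1Z)-3-(tert-butyldimethylsilyloxy)-1,2-dimethoxybuta-1,3-diene | C=C(O[Si](C)(C)C(C)(C)C)/C(OC)=C/OC
F7 | step 2 | cis-fused 7-(tert-butyldimethylsilyloxy)-5,6-dimethoxy-4a-(phenylsulfinyl)-2-(3,4,5-trimethoxyphenyl)-4a,5,8,8a-tetrahydro-4H-chromen-4-one (racemic, epimers at C5 and at sulfur) | O=C1C=C(c3cc(OC)c(OC)c(OC)c3)O[C@@H]2CC(O[Si](C)(C)C(C)(C)C)=C(OC)C(OC)[C@]12S(=O)c1ccccc1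
F8 | step 2 | 7-(tert-butyldimethylsilyloxy)-5,6-dimethoxy-2-(3,4,5-trimethoxyphenyl)-5,8-dihydro-4H-chromen-4-one (racemic) | COC1=C(O[Si](C)(C)C(C)(C)C)Cc2oc(-c3cc(OC)c(OC)c(OC)c3)cc(=O)c2C1OC
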